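Plan (labdane numbering, C1–C20)
1. Cuts: the C19–O feruloyl ester; C11–C12 (isoprenyl unit) and C9–C11; ring A at C3–C4; C1–C10 and C10–C20.
2. Forward: ring B is the ring of (R)-carvone. C20 and a C1–C3 acrolein unit are put on C10, the isopropenyl group is oxidised to the C4–C19 propionic acid, and both are tied into a temporary δ-lactone ring (C1–O–C19–C4–C5–C10).
3. Enabling feature: C4 of ring A is a quaternary carbon with an oxidised one-carbon branch (C19) and lies 1,4 across ring A from C1. With C19 as carboxyl and the lactone O on C1, the atoms C3=C2–C1–O–C19=C4 form an allyl/ketene-acetal array.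
4. An Ireland–Claisen rearrangement closes ring A last (C3–C4 made, C1–O broken) and expels O and C19 from the ring. The helpers go later: C1=C2 is hydrogenated, C9=O becomes C9=C11, and CO2H is reduced to C19H2OH.
5. The side chain is joined at C11–C12 by hydroboration/allyl–alkyl coupling, the C8 carbinol comes from the C7=C8 alkene of carvone, and the ferulate is attached last.
6. Stereochemistry: C5 from carvone; C10 by attack anti to the C5 chain; C1 by a closed aldol transition state, relayed to C4 by the suprafacial [3,3] shift; C9 and C8 by α-face attack opposite the axial C20 methyl.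

Key step: step 5

Remark: centres drawn without a stereo mark (C4, C9, C10 in 2–4; C4 in 6 and 7) are epimer mixtures that a later step makes planar. Commercial LDA and 9-BBN solutions are assumed.

Step 1
Reactants: 1 (R)-(−)-carvone
Product: 2 6-methylcarvone
Conditions: LDA, THF, −78 °C; MeI, −78 → 0 °C
Reagents that add atoms: methyl iodide, CI
Why: Kinetic α′-deprotonation and SN2 methylation of the cross-conjugated lithium enolate (enolate alkylation) should put C20 on C10; the epimer ratio at C10 does not matter because step 4 makes this centre planar again.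

Step 2
Reactants: 2 6-methylcarvone
Product: 3 diol (C9–OH and C19–OH)
Conditions: 9-BBN (2.5 equiv), THF, 0 °C → rt; then NaOH, H2O2, 0 °C
Reagents that add atoms: hydrogen peroxide, OO
Why: Brown hydroboration–oxidation: 9-BBN should add anti-Markovnikov to the 1,1-disubstituted isopropenyl group (boron on C19) and reduce the enone carbonyl 1,2 while sparing the trisubstituted ring alkene, and the new centres C4 and C9 arise as mixtures that steps 3 and 5 erase.

Step 3
Reactants: 3 diol
Product: 4 keto acid 2-(2,4-dimethyl-3-oxocyclohex-4-en-1-yl)propanoic acid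
Conditions: CrO3, H2SO4, H2O, acetone, 0 °C
Reagents that add atoms: water, O
Why: Jones oxidation should take the primary alcohol through the aldehyde hydrate to the C19 acid and the allylic alcohol back to the enone in one operation, the trisubstituted alkene being inert.

Step 4
Reactants: 4 keto acid; 5 acrolein
Product: 7 trans-fused 1α-vinyl δ-lactone, via aldol hydroxy acid 6 (not isolated)
Conditions: LDA (2.2 equiv), THF, −78 °C; 5, −78 °C; AcOH quench; then CSA (cat.), CH2Cl2, rt
Reagents that add atoms: none
Why: Directed aldol addition followed by acid-catalysed lactonisation: the carboxylate/C9–C10 enolate dianion should add 1,2 to acrolein on the ring face anti to the C5 side chain (C10: C1 α, C20 β), the closed Zimmerman–Traxler chair of the ring-locked (E)-enolate with the vinyl group equatorial should give the 1R carbinol, and closure of the trans-fused δ-lactone takes the aldol out of the retro-aldol equilibrium and lets a minor C1 epimer be separated.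

Step 5
Reactants: 7 trans-fused 1α-vinyl δ-lactone
Product: 10 bicyclic keto acid (ring A closed), via bis-silyl ketene acetal 8 (not isolated), via bis-silyl rearranged ester 9 (not isolated)
Conditions: LDA (2.6 equiv), TBSCl (3 equiv), THF–DMPU, −78 °C → rt; toluene, 110 °C; then 1 M HCl, THF, rt
Reagents that add atoms: tert-butyldimethylsilyl chloride, CC(C)(C)[Si](C)(C)Cl (its silyl groups stay only in 8 and 9)
Why: Double deprotonation and O-silylation should turn 7 into the cyclic silyl ketene acetal 8 (the enone is parked as its silyl dienol ether), in which the C1–O σ bond, the C2=C3 π bond and the C4=C19 π bond form the six-atom array of an Ireland–Claisen rearrangement, and heating breaks C1–O and makes C3–C4 in one concerted suprafacial [3,3] shift. The closest known reaction type is the Claisen rearrangement of silyl ketene acetals of 6-vinyl δ-lactones to cyclohex-3-enecarboxylic acids, which must pass a boat-like array because the ketene acetal is endocyclic. Ring A (C1, C2, C3, C4, C5, C10) closes by C3–C4 bonding, 6-(enolexo)-endo-trig in Baldwin terms, while the temporary lactone ring opens, so that O and C19 leave the ring and C2 and C3 enter it. The only new stereocentre, quaternary C4, is fixed by C1: the α-axial vinyl group can reach only the α face of C4, so C3 enters α, C19 is left β (axial, syn to C20) and C18 α (equatorial); the ring-locked ketene acetal has no E/Z ambiguity and both C4 epimers of 7 converge. The trans ring fusion holds the dihydropyran half-chair with the vinyl group axial and its terminus within van der Waals contact of C4, so little reorganisation is needed. The selectivity problem (lactone C4–H beside the more acidic enone γ-H) is met by silylating both sites and hydrolysing both silyl groups with acid, which also returns the enone to conjugation.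

Step 6
Reactants: 10 bicyclic keto acid
Product: 11 methyl ester of 10
Conditions: MeI, K2CO3, DMF, rt
Reagents that add atoms: methyl iodide, CI
Why: SN2 O-alkylation of the carboxylate avoids attack at the shielded axial carboxyl carbon, and the ester protects C19 through steps 7–12.

Step 7
Reactants: 11 methyl ester
Product: 12 enone ester with saturated ring A
Conditions: H2 (1 atm), RhCl(PPh3)3 (cat.), benzene–EtOH, rt
Reagents that add atoms: none
Why: Homogeneous hydrogenation with Wilkinson's catalyst should saturate the cis-disubstituted C1=C2 alkene left by the rearrangement and leave the trisubstituted conjugated C7=C8 alkene, as in the known selective 1,2-reduction of steroidal 1,4-dien-3-ones.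

Step 8
Reactants: 12 enone ester
Product: 13 9(11),7-diene ester
Conditions: Ph3PCH3Br, KOtBu, toluene, 90 °C
Reagents that add atoms: methyltriphenylphosphonium bromide, C[P+](c1ccccc1)(c1ccccc1)c1ccccc1.[Br-]
Why: Wittig methylenation under the potassium tert-butoxide/hot toluene conditions used for hindered ketones should convert C9=O into the C9=C11 methylene group, the hindered C19 ester being inert to the ylide.

Step 9
Reactants: 14 isoprene
Product: 15 (E)-1,4-dibromo-2-methylbut-2-ene
Conditions: Br2, CH2Cl2, −20 °C
Reagents that add atoms: bromine, BrBr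
Why: Electrophilic 1,4-addition of bromine to the diene should give the preferred (E)-1,4-dibromide.

Step 10
Reactants: 15 (E)-1,4-dibromo-2-methylbut-2-ene
Product: 16 2-(bromomethyl)buta-1,3-diene
Conditions: DMPU, 120 °C, reduced pressure, product distilled out
Reagents that add atoms: none
Why: Thermal 1,4-dehydrobromination (loss of a methyl hydrogen and the remote allylic bromide) in the basic dipolar solvent should give the cross-conjugated bromide, which is removed by distillation as it forms.

Step 11
Reactants: 13 9(11),7-diene ester; 16 2-(bromomethyl)buta-1,3-diene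
Product: 18 methyl labda-7,13(16),14-trien-19-oate, via C11 alkyl-9-BBN 17 (not isolated)
Conditions: 9-BBN, THF, 60 °C; then KOtBu, CuOAc (cat.), 16, THF, rt → 40 °C
Reagents that add atoms: 9-BBN, B1C2CCCC1CCC2 (its boron and ring stay only in 17)
Why: Brown hydroboration followed by copper-catalysed allyl–alkyl coupling of the alkyl-9-BBN ate complex: boron should go to the terminal C11 and hydrogen to C9 from the α face opposite the axial C20 methyl (sets 9α-H), and SN2 and SN2′ attack on the 2-vinylallyl bromide lead to the same C11–C12 bonded product.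

Step 12
Reactants: 18 methyl labda-7,13(16),14-trien-19-oate
Product: 19 methyl 7α,8α-epoxylabda-13(16),14-dien-19-oate
Conditions: mCPBA (1.0 equiv), CH2Cl2, −20 → 0 °C
Reagents that add atoms: 3-chloroperbenzoic acid, O=C(OO)c1cccc(Cl)c1
Why: Prilezhaev epoxidation: the electron-rich trisubstituted C7=C8 alkene should react before the conjugated mono- and 1,1-disubstituted alkenes of the side chain (as in the 6,7-selective epoxidation of myrcene), and from the α face because C20 shields the β face.

Step 13
Reactants: 19 epoxy ester
Product: 20 labda-13(16),14-diene-8α,19-diol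
Conditions: LiAlH4, THF, reflux; NaOH/H2O work-up
Reagents that add atoms: none
Why: SN2 hydride opening of the trisubstituted epoxide at the secondary C7 should leave the oxygen on C8 in its α configuration (8α-OH, 8β-CH3), the same reagent reduces the hindered ester to the C19 carbinol, and the unactivated diene is inert to LiAlH4.

Step 14
Reactants: 21 (E)-ferulic acid
Product: 23 4-O-TBS-(E)-ferulic acid, via bis-TBS ferulate 22 (not isolated)
Conditions: TBSCl (2.5 equiv), imidazole, DMF, rt; then AcOH–THF–H2O, rt
Reagents that add atoms: tert-butyldimethylsilyl chloride, CC(C)(C)[Si](C)(C)Cl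
Why: Silylation of phenol and acid followed by selective hydrolysis of the far more labile silyl ester masks the phenol so that it cannot compete as a nucleophile in step 15.

Step 15
Reactants: 20 labda-13(16),14-diene-8α,19-diol; 23 4-O-TBS-(E)-ferulic acid
Product: 24 8α-hydroxylabda-13(16),14-dien-19-yl 4-O-TBS-(E)-ferulate
Conditions: DCC, DMAP, CH2Cl2, 0 °C → rt
Reagents that add atoms: none
Why: Steglich esterification: only the primary C19 hydroxyl should be acylated because the tertiary 8α-hydroxyl does not react with the acylpyridinium ion, and the (E)-cinnamate geometry is untouched.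

Step 16
Reactants: 24 TBS-protected ester
Product: 25 8α-hydroxylabda-13(16),14-dien-19-yl (E)-ferulate (target)
Conditions: TBAF, AcOH, THF, 0 °C
Reagents that add atoms: none
Why: Fluoride cleaves the aryl silyl ether through the strong Si–F bond, and buffering with acetic acid keeps the phenoxide from attacking the ester.

Compound list
1 | (R)-(−)-carvone | CC1=CC[C@H](CC1=O)C(C)=C | starting material
2 | 6-methylcarvone, (5R)-2,6-dimethyl-5-(prop-1-en-2-yl)cyclohex-2-en-1-one, C6 (= C10) epimers | CC1=CC[C@@H](C(C)=C)C(C)C1=O | intermediate
3 | 5-(1-hydroxypropan-2-yl)-2,6-dimethylcyclohex-2-en-1-ol, ring C5 as in carvone, other centres mixed | CC1=CC[C@@H](C(C)CO)C(C)C1O | intermediate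
4 | 2-(2,4-dimethyl-3-oxocyclohex-4-en-1-yl)propanoic acid, ring C1 (= C5) as in carvone, C4 and C10 epimers | CC1=CC[C@@H](C(C)C(O)=O)C(C)C1=O | intermediate
5 | acrolein | C=CC=O | starting material
6 | aldol hydroxy acid: 4 carrying on C10 a β-methyl and an α-(1R)-1-hydroxyprop-2-enyl group, trans to the C5 chain | CC1=CC[C@@H](C(C)C(O)=O)[C@](C)([C@H](O)C=C)C1=O | intermediate (not isolated)
7 | δ-lactone C1–O–C19(=O)–C4–C5–C10 trans-fused to the enone ring; 1α-vinyl (1R), 5α-H, 10β-CH3, C4 epimers | O=C1[C@@]2(C)[C@@H](C=C)OC(=O)C(C)[C@@H]2CC=C1C | intermediate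
8 | bis-TBS derivative of 7: cyclic C4=C19 silyl ketene acetal and C9 silyl dienol ether | CC1=C(O[Si](C)(C)C(C)(C)C)[C@@]2(C)[C@@H](C=C)OC(O[Si](C)(C)C(C)(C)C)=C(C)[C@@H]2C=C1 | intermediate (not isolated)
9 | rearranged TBS ester (ring A closed, C1=C2) still carrying the C9 silyl dienol ether | CC1=C(O[Si](C)(C)C(C)(C)C)[C@@]2(C)C=CC[C@](C)(C(=O)O[Si](C)(C)C(C)(C)C)[C@@H]2C=C1 | intermediate (not isolated)
10 | 1,4a,6-trimethyl-5-oxo-1,2,4a,5,8,8a-hexahydronaphthalene-1-carboxylic acid; 4β-CO2H, 4α-CH3, 5α-H, 10β-CH3 | O=C1[C@@]2(C)C=CC[C@](C)(C(=O)O)[C@@H]2CC=C1C | intermediate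
11 | methyl ester of 10 | O=C1[C@@]2(C)C=CC[C@](C)(C(=O)OC)[C@@H]2CC=C1C | intermediate
12 | methyl 1,4a,6-trimethyl-5-oxo-1,2,3,4,4a,5,8,8a-octahydronaphthalene-1-carboxylate (same configuration) | O=C1[C@@]2(C)CCC[C@](C)(C(=O)OC)[C@@H]2CC=C1C | intermediate
13 | 5-methylidene analogue of 12 (C9=C11, C7=C8 diene) | C=C1[C@@]2(C)CCC[C@](C)(C(=O)OC)[C@@H]2CC=C1C | intermediate
14 | isoprene | C=CC(C)=C | starting material
15 | (E)-1,4-dibromo-2-methylbut-2-ene | BrC/C(C)=C/CBr | intermediate
16 | 2-(bromomethyl)buta-1,3-diene | C=CC(=C)CBr | intermediate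
17 | B-(C11)-alkyl-9-BBN from 13, 9α-H | C(B1C2CCCC1CCC2)[C@@H]3[C@@]4(C)CCC[C@](C)(C(=O)OC)[C@@H]4CC=C3C | intermediate (not isolated)
18 | methyl labda-7,13(16),14-trien-19-oate | C=CC(=C)CC[C@@H]1[C@@]2(C)CCC[C@](C)(C(=O)OC)[C@@H]2CC=C1C | intermediate
19 | methyl 7α,8α-epoxylabda-13(16),14-dien-19-oate | C=CC(=C)CC[C@@H]1[C@@]2(C)CCC[C@](C)(C(=O)OC)[C@@H]2C[C@H]3O[C@@]13C | intermediate
20 | labda-13(16),14-diene-8α,19-diol | C=CC(=C)CC[C@@H]1[C@@]2(C)CCC[C@](C)(CO)[C@@H]2CC[C@@]1(C)O | intermediate
21 | (E)-ferulic acid | COc1cc(/C=C/C(=O)O)ccc1O | starting material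
22 | TBS 4-O-TBS-(E)-ferulate | COc1cc(/C=C/C(=O)O[Si](C)(C)C(C)(C)C)ccc1O[Si](C)(C)C(C)(C)C | intermediate (not isolated)
23 | 4-O-TBS-(E)-ferulic acid | COc1cc(/C=C/C(=O)O)ccc1O[Si](C)(C)C(C)(C)C | intermediate
24 | 8α-hydroxylabda-13(16),14-dien-19-yl 4-O-TBS-(E)-ferulate | C=CC(=C)CC[C@@H]1[C@@]2(C)CCC[C@](C)(COC(=O)/C=C/c3ccc(O[Si](C)(C)C(C)(C)C)c(OC)c3)[C@@H]2CC[C@@]1(C)O | intermediate
25 | 8α-hydroxylabda-13(16),14-dien-19-yl (E)-ferulate (CNP0142252.1) | C=CC(=C)CC[C@@H]1[C@@]2(C)CCC[C@](C)(COC(=O)/C=C/c3ccc(O)c(OC)c3)[C@@H]2CC[C@@]1(C)O | target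

Total step count: 16. Longest linear sequence: 13 (steps 1–8, 11–13, 15, 16).

Steps most likely to fail

1. Step 5.
- What may go wrong: enolisation of the hindered tertiary C4–H may be slow or unselective beside the more acidic enone. The ketene acetal may also be lost by hydrolysis or C-silylation before it rearranges.
- Fallback (sets out from 7, comes back at 10): the same ring closure is run at the aldehyde level, without enolate or silicon. The lactone carbonyl alone should be reduced with DIBAL-H at −78 °C to the lactol F1, because the C9 ketone is shielded by C10 and the C8 methyl. MsCl/Et3N then dehydrates it to the 2-vinyl-3,4-dihydro-2H-pyran F2. This neutral enol ether holds the same six-atom array and should undergo the aliphatic Claisen rearrangement on heating in o-dichlorobenzene (about 200 °C, sealed vessel) to the C19 aldehyde F3. Pinnick oxidation of F3 gives 10.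

2. Step 4.
- What may go wrong: the aldol addition may reverse on warming, and facial selectivity at the aldehyde carbon (C1) may be poor.
- Fallback (sets out from 4, comes back at 6): the stereodetermining bond is changed from C10–C1 to C1–C2. The dianion of 4 is C-formylated with 2,2,2-trifluoroethyl formate to the β-keto aldehyde F4. Vinylmagnesium bromide then adds to the aldehyde of its magnesium chelate from the side of the small C20 methyl, which should give the same 1R carbinol 6. This is lactonised to 7 as in step 4.

3. Step 11.
- What may go wrong: boron-to-copper transfer of the β-branched alkyl group may be sluggish, and the dienyl bromide may be lost to tert-butoxide or to polymerisation.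
- Fallback (sets out from 13, comes back at 18): C12 is added first and the diene is then attached by an sp3–sp2 coupling. The borane 17 is oxidised (NaOH, H2O2) to the homoallylic alcohol F5. Dess–Martin oxidation gives the aldehyde F6, and salt-free Wittig methylenation at low temperature gives the C9 vinyl compound F7. 9-BBN should hydroborate only the monosubstituted alkene to give the C12 alkyl-9-BBN F8. B-alkyl Suzuki–Miyaura coupling of F8 with chloroprene (Pd catalyst, aqueous base) gives 18.

Further compounds
F1 | step 5 | lactol of 7 (C19 hemiacetal) | O=C1[C@@]2(C)[C@@H](C=C)OC(O)C(C)[C@@H]2CC=C1C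
F2 | step 5 | 2-vinyl-3,4-dihydro-2H-pyran (C4=C19 enol ether) trans-fused to the enone ring | O=C1[C@@]2(C)[C@@H](C=C)OC=C(C)[C@@H]2CC=C1C
F3 | step 5 | C19 aldehyde analogue of 10 | O=C1[C@@]2(C)C=CC[C@](C)(C=O)[C@@H]2CC=C1C
F4 | step 4 | 10α-formyl keto acid (β-keto aldehyde from 4) | CC1=CC[C@@H](C(C)C(O)=O)[C@](C)(C=O)C1=O
F5 | step 11 | C11 alcohol from 17 (9α-H) | OC[C@@H]1[C@@]2(C)CCC[C@](C)(C(=O)OC)[C@@H]2CC=C1C
F6 | step 11 | C11 aldehyde | O=C[C@@H]1[C@@]2(C)CCC[C@](C)(C(=O)OC)[C@@H]2CC=C1C
F7 | step 11 | C9 vinyl compound (C11=C12) | C=C[C@@H]1[C@@]2(C)CCC[C@](C)(C(=O)OC)[C@@H]2CC=C1C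
F8 | step 11 | B-(C12)-alkyl-9-BBN | C(CB1C2CCCC1CCC2)[C@@H]3[C@@]4(C)CCC[C@](C)(C(=O)OC)[C@@H]4CC=C3C
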